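The 1,2-dioxolane (O1–O2–C3–C4–C5) hides a C2 axis: C3 and C5 each carry a methyl group and a CH2–C arm, with the methyls trans. Both ring C–O bonds are therefore disconnected to hydrogen peroxide and a C2-symmetric bis(2-methyloxetane), two temporary four-membered rings made only to be cleaved. In one operation H2O2 opens one oxetane at its quaternary carbon and the hydroperoxide so formed opens the second (5-exo), which closes the dioxolane, sets both quaternary stereocentres by double inversion and frees two equivalent hydroxyethyl arms. One arm becomes the acetic acid, the other is tosylated and joined to a C13 trienyl Grignard reagent.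

Key step: step 5

Assumption: the LaLi3 tris[(S)-binaphthoxide] complex is taken to deliver the methylide to the ketone face that gives the (S)-epoxide in step 4; if the sense is the opposite, the (R)-binaphthoxide complex is used.

Step 1
Reactants: 1 (R)-mevalonolactone
Product: 2 (3R)-3,5-dihydroxy-N-methoxy-N,3-dimethylpentanamide
Conditions: MeNH(OMe)·HCl, i-PrMgCl, THF, −20 → 0 °C
Reagents that add atoms: N,O-dimethylhydroxylamine hydrochloride, CNOC.Cl
Why: Weinreb aminolysis of the lactone by the chloromagnesium amide of MeNH(OMe) should open the ring to the hydroxy amide; the carbinol stereocentre is not touched.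

Step 2
Reactants: 2 (3R)-3,5-dihydroxy-N-methoxy-N,3-dimethylpentanamide
Product: 4 N-methoxy-N-methyl-2-[(2R)-2-methyloxetan-2-yl]acetamide, via primary tosylate 3 (not isolated)
Conditions: KOtBu (1.05 equiv), TsCl (1.0 equiv), THF, −10 °C; then KOtBu (1.1 equiv), 0 °C → rt
Reagents that add atoms: none
Why: One-pot selective sulfonylation of the primary alkoxide and intramolecular Williamson etherification (4-exo-tet) by the tertiary alkoxide should close the oxetane with retention, because the C–O bond at the stereocentre is never broken.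

Step 3
Reactants: 4 N-methoxy-N-methyl-2-[(2R)-2-methyloxetan-2-yl]acetamide
Product: 5 1-[(2R)-2-methyloxetan-2-yl]propan-2-one
Conditions: MeMgBr (1.5 equiv), THF, −20 → 0 °C; aq. NH4Cl
Reagents that add atoms: methylmagnesium bromide, C[Mg]Br
Why: Weinreb ketone synthesis, in which the chelated tetrahedral magnesium adduct prevents over-addition and the oxetane is inert to the Grignard reagent at low temperature.

Step 4
Reactants: 5 1-[(2R)-2-methyloxetan-2-yl]propan-2-one
Product: 7 (2R,2'R)-2,2'-methylenebis(2-methyloxetane), via epoxy oxetane 6 (not isolated)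
Conditions: dimethylsulfoxonium methylide (1.2 equiv, THF stock solution), LaLi3[(S)-binaphthoxide]3 (5 mol%), (2,4,6-(MeO)3C6H2)3P=O (5 mol%), 5 Å MS, THF, rt; then more ylide (1.2 equiv) and catalyst (15 mol%), 45 °C
Reagents that add atoms: dimethylsulfoxonium methylide, C[S+](C)(=O)[CH2-]
Why: Catalytic asymmetric Corey–Chaykovsky epoxidation followed in the same pot by sulfur ylide ring expansion of the epoxide (attack at the epoxide CH2, then 4-exo-tet loss of DMSO) should set the new quaternary centre under catalyst control and leave it untouched in the expansion, giving the C2-symmetric (R,R) bis-oxetane.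

Step 5
Reactants: 7 (2R,2'R)-2,2'-methylenebis(2-methyloxetane)
Product: 9 2,2'-[(3S,5S)-3,5-dimethyl-1,2-dioxolane-3,5-diyl]di(ethan-1-ol), via hydroperoxy alcohol 8 (not isolated)
Conditions: H2O2 (2 equiv, dry ethereal solution), Me3SiOTf (0.2 equiv), Et2O, −78 → 0 °C
Reagents that add atoms: hydrogen peroxide, OO
Why: Me3SiOTf activates one oxetane oxygen and H2O2 attacks the quaternary carbon from the rear (SN2-like, at the carbon best able to bear positive charge) to give hydroperoxy alcohol 8, whose OOH group, an alpha-effect nucleophile held three atoms from the second activated oxetane, then opens that ring in the same way. The closest known reaction types are the Lewis acid-promoted perhydrolysis of 2,2-disubstituted oxetanes and the intramolecular hydroperoxide–oxetane cyclisation, run here in tandem so that hydrogen peroxide serves twice as an O-nucleophile. The dioxolane is closed in the 5-exo-tet mode, the breaking C–O bond lying outside the new ring. C3 and C5 are both set stereospecifically by inversion of the (R)-configured oxetane carbons, so (R,R)-7 should give (S,S)-9 with trans methyl groups; C2 symmetry makes the order of the two openings irrelevant. The step needs regioselectivity for the quaternary over the CH2–O carbon, secured by the cation-stabilising substitution, and it needs the 5-exo attack by OOH to outrun a second intermolecular perhydrolysis and a 6-exo attack by the freed hydroxyl, secured by the small excess of H2O2, the higher nucleophilicity of OOH and the smaller ring.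

Step 6
Reactants: 9 2,2'-[(3S,5S)-3,5-dimethyl-1,2-dioxolane-3,5-diyl]di(ethan-1-ol)
Product: 10 2-[(3S,5S)-5-(2-hydroxyethyl)-3,5-dimethyl-1,2-dioxolan-3-yl]ethyl 4-methylbenzenesulfonate
Conditions: TsCl (1.1 equiv), Ag2O (1.5 equiv), KI (0.2 equiv), CH2Cl2, 0 °C → rt
Reagents that add atoms: p-toluenesulfonyl chloride, Cc1ccc(cc1)S(Cl)(=O)=O
Why: Silver oxide-mediated monosulfonylation of a symmetric diol (Ag2O/KI method); the two hydroxyethyl arms are homotopic through the C2 axis, so sulfonylation of either gives the same compound.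

Step 7
Reactants: 10 2-[(3S,5S)-5-(2-hydroxyethyl)-3,5-dimethyl-1,2-dioxolan-3-yl]ethyl 4-methylbenzenesulfonate
Product: 11 2-[(3R,5S)-3,5-dimethyl-5-{2-[(4-methylbenzenesulfonyl)oxy]ethyl}-1,2-dioxolan-3-yl]acetic acid
Conditions: TEMPO (0.2 equiv), PhI(OAc)2 (2.5 equiv), MeCN/H2O 1:1, rt
Reagents that add atoms: water, O
Why: TEMPO/PhI(OAc)2 oxidation in aqueous acetonitrile takes the primary alcohol through the aldehyde hydrate to the acid, while the tosylate and the dialkyl peroxide are inert to the oxoammonium oxidant.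

Step 8
Reactants: 12 (3Z)-hex-3-en-1-ol
Product: 13 5-{[(3Z)-hex-3-en-1-yl]sulfanyl}-1-phenyl-1H-tetrazole
Conditions: 1-phenyl-1H-tetrazole-5-thiol, PPh3, DIAD, THF, 0 °C → rt
Reagents that add atoms: 1-phenyl-1H-tetrazole-5-thiol, Sc1nnnn1-c1ccccc1
Why: Mitsunobu thioetherification of the primary alcohol; the (Z)-alkene is not affected.

Step 9
Reactants: 13 5-{[(3Z)-hex-3-en-1-yl]sulfanyl}-1-phenyl-1H-tetrazole
Product: 14 5-{[(3Z)-hex-3-en-1-yl]sulfonyl}-1-phenyl-1H-tetrazole
Conditions: (NH4)6Mo7O24·4H2O (10 mol%), 30% aq. H2O2 (5 equiv), EtOH, 0 °C → rt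
Reagents that add atoms: hydrogen peroxide, OO
Why: Molybdate-catalysed peroxide oxidation of sulfide to sulfone is chemoselective for sulfur over the isolated (Z)-alkene.

Step 10
Reactants: 15 6-bromohex-1-ene, 16 (2E)-but-2-enal
Product: 17 (2E)-7-bromohept-2-enal
Conditions: second-generation Grubbs catalyst RuCl2(=CHPh)(PCy3)(H2IMes) (2 mol%), 16 (3 equiv), CH2Cl2, 40 °C
Reagents that add atoms: none
Why: Olefin cross-metathesis of a terminal alkene and an electron-poor enal partner should give the (E)-enal selectively with loss of propene.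

Step 11
Reactants: 14 5-{[(3Z)-hex-3-en-1-yl]sulfonyl}-1-phenyl-1H-tetrazole, 17 (2E)-7-bromohept-2-enal
Product: 18 (3Z,6E,8E)-13-bromotrideca-3,6,8-triene
Conditions: KHMDS (1.1 equiv), DME, −60 °C → rt
Reagents that add atoms: none
Why: Julia–Kocienski olefination of the sulfonyl carbanion and the enal (addition, Smiles rearrangement, loss of SO2 and tetrazolate) should form the new C=C bond (E)-selectively, completing the (E,E)-diene while the (Z)-alkene is preserved and the primary bromide stays intact at low temperature.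

Step 12
Reactants: 11 2-[(3R,5S)-3,5-dimethyl-5-{2-[(4-methylbenzenesulfonyl)oxy]ethyl}-1,2-dioxolan-3-yl]acetic acid, 18 (3Z,6E,8E)-13-bromotrideca-3,6,8-triene
Product: 21 2-[(3R,5S)-3,5-dimethyl-5-[(7E,9E,12Z)-pentadeca-7,9,12-trien-1-yl]-1,2-dioxolan-3-yl]acetic acid, via trienylmagnesium bromide 19 (not isolated), via bromomagnesium carboxylate 20 (not isolated)
Conditions: 18, Mg, THF, rt; separately 11, MeMgBr (1.0 equiv), THF, −40 °C; combine (19, 1.5 equiv), Li2CuCl4 (5 mol%), −40 → 0 °C; aq. NH4Cl, then citric acid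
Reagents that add atoms: none
Why: Copper-catalysed alkyl–alkyl cross-coupling of a Grignard reagent and a primary tosylate (Kochi/Fouquet–Schlosser type) should be much faster at low temperature than attack on the hindered di-tertiary peroxide or on the magnesium carboxylate, and no stereocentre or alkene is touched.

Compound list
1 | (R)-mevalonolactone, (4R)-4-hydroxy-4-methyloxan-2-one | C[C@@]1(O)CCOC(=O)C1 | starting material
2 | (3R)-3,5-dihydroxy-N-methoxy-N,3-dimethylpentanamide | CON(C)C(=O)C[C@](C)(O)CCO | intermediate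
3 | (3R)-3-hydroxy-5-[methoxy(methyl)amino]-3-methyl-5-oxopentyl 4-methylbenzenesulfonate | CON(C)C(=O)C[C@](C)(O)CCOS(=O)(=O)c1ccc(C)cc1 | intermediate
4 | N-methoxy-N-methyl-2-[(2R)-2-methyloxetan-2-yl]acetamide | CON(C)C(=O)C[C@@]1(C)CCO1 | intermediate
5 | 1-[(2R)-2-methyloxetan-2-yl]propan-2-one | CC(=O)C[C@@]1(C)CCO1 | intermediate
6 | (2R)-2-methyl-2-{[(2S)-2-methyloxiran-2-yl]methyl}oxetane | C[C@@]1(CO1)C[C@@]1(C)CCO1 | intermediate
7 | (2R,2'R)-2,2'-methylenebis(2-methyloxetane) | C[C@@]1(CCO1)C[C@@]1(C)CCO1 | intermediate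
8 | (3S)-3-hydroperoxy-3-methyl-4-[(2R)-2-methyloxetan-2-yl]butan-1-ol | OCC[C@](C)(OO)C[C@@]1(C)CCO1 | intermediate
9 | 2,2'-[(3S,5S)-3,5-dimethyl-1,2-dioxolane-3,5-diyl]di(ethan-1-ol) | OCC[C@@]1(C)C[C@](C)(CCO)OO1 | intermediate
10 | 2-[(3S,5S)-5-(2-hydroxyethyl)-3,5-dimethyl-1,2-dioxolan-3-yl]ethyl 4-methylbenzenesulfonate | Cc1ccc(cc1)S(=O)(=O)OCC[C@@]1(C)C[C@](C)(CCO)OO1 | intermediate
11 | 2-[(3R,5S)-3,5-dimethyl-5-{2-[(4-methylbenzenesulfonyl)oxy]ethyl}-1,2-dioxolan-3-yl]acetic acid | Cc1ccc(cc1)S(=O)(=O)OCC[C@@]1(C)C[C@](C)(CC(=O)O)OO1 | intermediate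
12 | (3Z)-hex-3-en-1-ol | CC/C=C\CCO | starting material
13 | 5-{[(3Z)-hex-3-en-1-yl]sulfanyl}-1-phenyl-1H-tetrazole | CC/C=C\CCSc1nnnn1-c1ccccc1 | intermediate
14 | 5-{[(3Z)-hex-3-en-1-yl]sulfonyl}-1-phenyl-1H-tetrazole | CC/C=C\CCS(=O)(=O)c1nnnn1-c1ccccc1 | intermediate
15 | 6-bromohex-1-ene | C=CCCCCBr | starting material
16 | (2E)-but-2-enal (crotonaldehyde) | C/C=C/C=O | starting material
17 | (2E)-7-bromohept-2-enal | O=C/C=C/CCCCBr | intermediate
18 | (3Z,6E,8E)-13-bromotrideca-3,6,8-triene | CC/C=C\C/C=C/C=C/CCCCBr | intermediate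
19 | [(5E,7E,10Z)-trideca-5,7,10-trien-1-yl]magnesium bromide | CC/C=C\C/C=C/C=C/CCCC[Mg]Br | intermediate
20 | bromomagnesium 2-[(3R,5S)-3,5-dimethyl-5-{2-[(4-methylbenzenesulfonyl)oxy]ethyl}-1,2-dioxolan-3-yl]acetate | Cc1ccc(cc1)S(=O)(=O)OCC[C@@]1(C)C[C@](C)(CC(=O)O[Mg]Br)OO1 | intermediate
21 | 2-[(3R,5S)-3,5-dimethyl-5-[(7E,9E,12Z)-pentadeca-7,9,12-trien-1-yl]-1,2-dioxolan-3-yl]acetic acid | CC/C=C\C/C=C/C=C/CCCCCC[C@@]1(C)C[C@](C)(CC(=O)O)OO1 | target

Total step count: 12. Longest linear sequence: 8 steps (steps 1–7 and 12); steps 8–11 build the side-chain fragment in parallel.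

Steps most likely to fail

Step 5. The Lewis acid-activated tertiary C–O bonds may ionise before hydrogen peroxide arrives, which would erode the double inversion. The freed hydroxyl may also close a six-membered ether onto the second oxetane, or a second intermolecular perhydrolysis may outpace ring closure. The fallback sets out from ketone 5 and forms the two ring C–O bonds and the C3 substituent separately. Perhydrolysis of its single oxetane (ethereal H2O2, Me3SiOTf, inversion at the quaternary carbon) gives a hydroperoxy ketone that closes to the cyclic peroxyhemiketal. Methanol and PPTS in the same pot convert this into 2-[(3S)-5-methoxy-3,5-dimethyl-1,2-dioxolan-3-yl]ethan-1-ol F1. Tosylation (TsCl, pyridine) should give 2-[(3S)-5-methoxy-3,5-dimethyl-1,2-dioxolan-3-yl]ethyl 4-methylbenzenesulfonate F2. Ionisation with TiCl4 to the peroxycarbenium ion and Mukaiyama-type capture by 1,1-bis(trimethylsilyloxy)ethene should then give, after aqueous work-up, acid 11, where the route is rejoined. The new centre is set only by approach anti to the larger C5 substituent, so the C3 epimer would have to be separated.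

Step 4. The basic ylide may enolise the ketone towards the oxetane-bearing CH2 and trigger β-elimination with opening of the strained ring, and catalyst control on this β-alkoxy ketone may be incomplete. The fallback sets out from ketone 5 and builds the second carbinol centre by C–C bond formation under non-basic conditions. Catalytic asymmetric allylboration (allyldiisopropoxyborane, 3,3'-dibromo-BINOL of the enantiomer that gives the (R)-carbinol) should give (2R)-2-methyl-1-[(2R)-2-methyloxetan-2-yl]pent-4-en-2-ol F3. Ozonolysis with NaBH4 work-up gives (3R)-3-methyl-4-[(2R)-2-methyloxetan-2-yl]butane-1,3-diol F4. Treatment with KOtBu/TsCl as in step 2, through (3R)-3-hydroxy-3-methyl-4-[(2R)-2-methyloxetan-2-yl]butyl 4-methylbenzenesulfonate F5, closes the second oxetane and returns to bis-oxetane 7.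

Step 12. Reductive cleavage of the O–O bond by the organomagnesium or organocopper species may compete with substitution at the tosylate. The fallback sets out from sulfone 14 and tosyloxy acid 11 and replaces the Grignard reagent by a borane. Julia–Kocienski olefination of 14 (KHMDS, DME) uses (2E)-hepta-2,6-dienal F6, itself made by Wittig reaction of pent-4-enal with (triphenylphosphoranylidene)acetaldehyde, and should give (5E,7E,10Z)-trideca-1,5,7,10-tetraene F7. 9-BBN-H should hydroborate only the terminal vinyl group to give 9-[(5E,7E,10Z)-trideca-5,7,10-trien-1-yl]-9-borabicyclo[3.3.1]nonane F8. Alkyl–alkyl Suzuki–Miyaura coupling of F8 with tosylate 11 as its carboxylate (Pd(OAc)2, P(t-Bu)2Me, NaOH, dioxane, 50 °C) should give target 21.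

Further compounds
F1 | step 5 | 2-[(3S)-5-methoxy-3,5-dimethyl-1,2-dioxolan-3-yl]ethan-1-ol | COC1(C)C[C@](C)(CCO)OO1
F2 | step 5 | 2-[(3S)-5-methoxy-3,5-dimethyl-1,2-dioxolan-3-yl]ethyl 4-methylbenzenesulfonate | COC1(C)C[C@](C)(CCOS(=O)(=O)c2ccc(C)cc2)OO1
F3 | step 4 | (2R)-2-methyl-1-[(2R)-2-methyloxetan-2-yl]pent-4-en-2-ol | C=CC[C@@](C)(O)C[C@@]1(C)CCO1
F4 | step 4 | (3R)-3-methyl-4-[(2R)-2-methyloxetan-2-yl]butane-1,3-diol | OCC[C@@](C)(O)C[C@@]1(C)CCO1
F5 | step 4 | (3R)-3-hydroxy-3-methyl-4-[(2R)-2-methyloxetan-2-yl]butyl 4-methylbenzenesulfonate | Cc1ccc(cc1)S(=O)(=O)OCC[C@@](C)(O)C[C@@]1(C)CCO1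
F6 | step 12 | (2E)-hepta-2,6-dienal | C=CCC/C=C/C=O
F7 | step 12 | (5E,7E,10Z)-trideca-1,5,7,10-tetraene | CC/C=C\C/C=C/C=C/CCC=C
F8 | step 12 | 9-[(5E,7E,10Z)-trideca-5,7,10-trien-1-yl]-9-borabicyclo[3.3.1]nonane | CC/C=C\C/C=C/C=C/CCCCB1C2CCCC1CCC2
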